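The numbers in the tables are simulated on assumed constants; scatter was added.

The ratio I would watch in these flasks is c(Z) in larch over c(Z) in alder, summed over the readings from 6.3 min on, which I call the larch-over-alder ratio 0.522: it compares equal times, and it uses the readings that stand highest above the scatter.

all flasks: J 0.100 M
- alder: L 0.300 M; X 0.00500 M
- oak: L 0.300 M; X 0.00750 M
- cedar: L 0.300 M; X 0.00500 M; Z 0.0500 M
- larch: L 0.600 M; X 0.00500 M
- ash: L 0.600 M; X 0.00250 M; time 12 min

| alder run: time / min | alder run: [Z] / M | oak run: time / min | oak run: [Z] / M | cedar run: time / min | cedar run: [Z] / M | larch run: time / min | larch run: [Z] / M |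
|---|---|---|---|---|---|---|---|
| 0.68 | 0 | 0.68 | 0.0032 | 0.68 | 0.0481 | 0.68 | 0.0023 |
| 2.1 | 0.0072 | 2.1 | 0.0093 | 2.1 | 0.0478 | 2.1 | 0.0047 |
| 4.0 | 0.0101 | 4.0 | 0.0187 | 4.0 | 0.0430 | 4.0 | 0.0072 |
| 6.3 | 0.0157 | 6.3 | 0.0246 | 6.3 | 0.0410 | 6.3 | 0.0077 |
| 9.0 | 0.0195 | 9.0 | 0.0270 | 9.0 | 0.0367 | 9.0 | 0.0109 |
| 12 | 0.0226 | 12 | 0.0276 | 12 | 0.0356 | 12 | 0.0116 |

(scatter of a reading: 0.001 M)

- Overall: J + L -> Z, with X as catalyst.
- Constant volume, constant temperature.
- What is held in complexes is read along with the free species.
- "The second partner" is L.
- An order is taken over about fifteen percent of the charge, up and down.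

- the power of [X] that the first rate follows, about the charge of the alder run; measure it at two percent of J made into Z
- the power of [L] that the first rate follows, about the charge of the alder run; measure it at two percent of J made into Z
- Z in the ash run at 12 min, as a share of the J charged

I turn the settings one at a time. By hand, more X should scale Z with the charge ratio of 1.50, and oak over alder gives 1.62 on the readings at 2.1 min and 4.0 min and 1.37 on the late ones, so these lie on either side of it and I commit to power one. By hand, charged Z should climb further, yet cedar falls from 0.0481 M to 0.0356 M, so Z is being lost; if that loss goes with c(Z), it shrinks larch and alder by nearly the same factor at equal times and drops out of the larch-over-alder ratio. By hand, L as a reagent should raise the rate when doubled, but larch stands lower than alder. The order in L I read is therefore −0.937. A late ratio also carries the J already used, and oak has made more Z than alder while larch has made less, which brings oak's ratio down towards one and larch's up towards it. Ash has the L of larch and half its X, so at power one I take half of larch's reading at 12 min, which makes Z in ash 5.80% of the J charged.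

The forecast gave 1.3, −0.4 and 7.5%, saying “So L inhibits, with an order of about −0.4 and possibly stronger later.”

The flask gives 1.1 in X, −0.93 in L and 6.61% for ash, and at two percent of J turned, the rate of larch over that of alder is 0.50, where my larch-over-alder ratio read 0.522.

    X + J → XJ (162.6 M⁻¹ min⁻¹)
    XJ + L → Ek (678.0 M⁻¹ min⁻¹)
    Ek → Z + X (10.26 min⁻¹)
    X + L ⇌ XL, settled at all times (59.30 M⁻¹)
    Z → Vy (0.1116 min⁻¹)

The larch-over-alder ratio stands near half because L holds X as XL, the resting state of X. In the run with that tying up taken away, the order in L goes from −0.93 to 0.023, and that power, put on the L of larch over the L of alder, gives 1.02 in place of the 0.522 I read. In ash, with the L of larch, the same change lifts Z at 12 min from 6.61% to 42.3% of the J charged.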